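**Retrosynthetic overview**
- The strategy rests on the C3–C4 bond of the 2,3-dihydro-1-benzoxepine ring (O1, C2, C3, C4, C5, C5a, C9a). It joins two sp2 carbons: C3, which carries the exocyclic CH2, and C4 of the cis ring alkene C4=C5.
- Key disconnection: C3–C4 plus one exocyclic C–H. A (Z)-alkenyl–Pd at C4 adds 7-exo-dig across the alkyne of an aryl propargyl ether (internal alkyne carbon becomes C3, terminal carbon becomes =CH2), and formate supplies the hydride.
- The oxepine is the only ring formed; the benzene ring is bought.
- The precursor comes from 5-(chloromethyl)salicylaldehyde: stearate by carboxylate displacement of the benzylic chloride, O1–C2 by phenol propargylation, the (Z)-CH=CHBr arm by Wittig bromomethylenation of the formyl group.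

Key step: step 4

Remark: the target has no stereocentre and is achiral, so there is no enantiomer to select; the only stereochemical element is the cis C4=C5 ring alkene, which is fixed by the (Z)-bromoalkene and then by the ring.

**Step 1**
Reactants: 1 5-(chloromethyl)-2-hydroxybenzaldehyde; 2 stearic acid
Product: 4 3-formyl-4-hydroxybenzyl stearate, via caesium stearate 3 (not isolated)
Conditions: 2 (1.0 equiv), Cs2CO3 (0.5 equiv), DMF, 50 °C until gas evolution ends; then 1 (1.1 equiv), rt
Reagents that add atoms: stearic acid (2), CCCCCCCCCCCCCCCCCC(=O)O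
Why: Caesium-carboxylate esterification (nucleophilic displacement at an activated para-hydroxybenzylic chloride); the weakly basic stearate should leave the phenol un-ionised, so phenol O-benzylation does not compete.

**Step 2**
Reactants: 4 3-formyl-4-hydroxybenzyl stearate; 5 propargyl bromide
Product: 6 3-formyl-4-(prop-2-yn-1-yloxy)benzyl stearate
Conditions: 5 (1.3 equiv), K2CO3 (1.5 equiv), DMF, 0 °C to rt
Reagents that add atoms: propargyl bromide (5), C#CCBr
Why: Williamson ether synthesis; the ortho-formyl phenol is ionised by K2CO3 and O-alkylated by the propargylic bromide at room temperature, and the electron-withdrawing formyl group should keep the phenoxide from expelling the para-benzylic stearate.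

**Step 3**
Reactants: 6 3-formyl-4-(prop-2-yn-1-yloxy)benzyl stearate; 7 (bromomethyl)triphenylphosphonium bromide
Product: 9 3-[(Z)-2-bromovinyl]-4-(prop-2-yn-1-yloxy)benzyl stearate, via bromomethylenetriphenylphosphorane 8 (not isolated)
Conditions: 7 (1.5 equiv), KOtBu (1.4 equiv), THF, −78 °C, 1 h; then 6, −78 °C; quench with aq. NH4Cl at −78 °C
Reagents that add atoms: (bromomethyl)triphenylphosphonium bromide (7), BrC[P+](c1ccccc1)(c1ccccc1)c1ccccc1.[Br-]
Why: Wittig bromomethylenation with the non-stabilised α-bromo ylide, whose kinetic cis-oxaphosphetane should favour the (Z)-bromoalkene; with base kept below the amount of phosphonium salt and a cold quench, loss of HBr, alkyne deprotonation and attack on the ester are not expected.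

**Step 4**
Reactants: 9 3-[(Z)-2-bromovinyl]-4-(prop-2-yn-1-yloxy)benzyl stearate
Product: 12 (3-methylene-2,3-dihydro-1-benzoxepin-7-yl)methyl stearate, via alkenylpalladium bromide 10 (not isolated), via cyclised alkenylpalladium bromide 11 (not isolated)
Conditions: Pd(PPh3)4 (5 mol%), HCO2Na (1.5 equiv, fine suspension), degassed dry DMF (0.02 M), 70 °C, Ar
Reagents that add atoms: none
Why: Pd(0) should insert into the alkenyl C–Br bond with retention to give the (Z)-alkenylpalladium bromide 10; syn-carbopalladation of the tethered terminal alkyne then forms C3–C4 and places Pd on the exocyclic carbon (11); bromide–formate exchange, loss of CO2 and C–H reductive elimination give the =CH2 group and return Pd(0). The closest known reaction type is the Pd-catalysed reductive cyclisation of aryl and alkenyl halides onto tethered alkynes with formate as hydride source (alkyne carbopalladation with hydride capture), which is established for seven-membered benzo-fused rings. The oxepine closes in the 7-exo-dig mode. No stereocentre is created; the cis C4=C5 geometry comes from the (Z)-bromide and is held by the ring, and the exocyclic alkene carries two hydrogens. Exo closure is favoured over 8-endo by the short O–CH2 tether and the cis-alkene/arene backbone, which hold Pd–C4 over the internal alkyne carbon. Cyclisation ahead of hydride capture is favoured by the low stationary formate concentration and high dilution (which also disfavours intermolecular alkyne coupling), and the weakly basic formate should spare the para-alkoxybenzyl stearate and avoid loss of HBr.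

**Compound list**
1 | 5-(chloromethyl)-2-hydroxybenzaldehyde | O=Cc1cc(CCl)ccc1O | starting material
2 | stearic acid (octadecanoic acid) | CCCCCCCCCCCCCCCCCC(=O)O | starting material
3 | caesium stearate | CCCCCCCCCCCCCCCCCC(=O)[O-].[Cs+] | intermediate
4 | 3-formyl-4-hydroxybenzyl stearate | O=Cc1cc(COC(=O)CCCCCCCCCCCCCCCCC)ccc1O | intermediate
5 | propargyl bromide (3-bromoprop-1-yne) | C#CCBr | starting material
6 | 3-formyl-4-(prop-2-yn-1-yloxy)benzyl stearate | O=Cc1cc(COC(=O)CCCCCCCCCCCCCCCCC)ccc1OCC#C | intermediate
7 | (bromomethyl)triphenylphosphonium bromide | BrC[P+](c1ccccc1)(c1ccccc1)c1ccccc1.[Br-] | starting material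
8 | (bromomethylene)triphenylphosphorane | BrC=P(c1ccccc1)(c1ccccc1)c1ccccc1 | intermediate
9 | 3-[(Z)-2-bromovinyl]-4-(prop-2-yn-1-yloxy)benzyl stearate | Br/C=C\c1cc(COC(=O)CCCCCCCCCCCCCCCCC)ccc1OCC#C | intermediate
10 | (Z)-alkenylpalladium(II) bromide formed from 9 by oxidative addition (PPh3 ligands on Pd not drawn) | Br[Pd]/C=C\c1cc(COC(=O)CCCCCCCCCCCCCCCCC)ccc1OCC#C | intermediate
11 | cyclised exocyclic alkenylpalladium(II) bromide, Pd cis to C4 (PPh3 ligands on Pd not drawn) | Br[Pd]/C=C1/COc2ccc(COC(=O)CCCCCCCCCCCCCCCCC)cc2C=C1 | intermediate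
12 | (3-methylene-2,3-dihydro-1-benzoxepin-7-yl)methyl stearate | C=C1C=Cc2cc(COC(=O)CCCCCCCCCCCCCCCCC)ccc2OC1 | target

**Totals**
Total step count: 4. Longest linear sequence: 4 steps (1 → 4 → 6 → 9 → 12).

**Steps most likely to fail**

Step 4. Several processes may divert the alkenylpalladium species: hydride capture before ring closure (plain hydrodebromination), intermolecular coupling through the terminal alkyne C–H, and Pd-mediated cleavage of the aryl propargyl ether. Pd–H isomerisation or over-reduction of the product diene is also possible, and any (E)-bromoalkene carried over from step 3 cannot cyclise. The fallback closes the ring at C4=C5 by an intramolecular Wittig reaction. It sets out from 4: alkylation of the phenol with excess 3-chloro-2-(chloromethyl)prop-1-ene (K2CO3, DMF, rt) should give 4-{[2-(chloromethyl)prop-2-en-1-yl]oxy}-3-formylbenzyl stearate F1. Triphenylphosphine in MeCN at 60 °C should convert it into {2-[(2-formyl-4-{[(octadecanoyl)oxy]methyl}phenoxy)methyl]prop-2-en-1-yl}triphenylphosphonium chloride F2. K2CO3 with catalytic 18-crown-6 in CH2Cl2 at reflux under high dilution should generate the allylic ylide F3, which condenses with the formyl group. The seven-membered ring allows only the cis alkene, so the fallback comes back to the route at 12.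

Step 3. The kinetic Z-selectivity of the Wittig step may erode, and residual alkoxide may eliminate HBr from the product or deprotonate the alkyne. The fallback sets the geometry by trans-selective hydrodebromination of a 1,1-dibromoalkene and keeps the alkyne silyl-capped meanwhile. It sets out from 4: alkylation with 3-bromo-1-(trimethylsilyl)prop-1-yne (K2CO3, DMF, rt) should give 3-formyl-4-{[3-(trimethylsilyl)prop-2-yn-1-yl]oxy}benzyl stearate F4. Ramirez dibromo-olefination (CBr4, PPh3, CH2Cl2, 0 °C) should give 3-(2,2-dibromovinyl)-4-{[3-(trimethylsilyl)prop-2-yn-1-yl]oxy}benzyl stearate F5. Pd-catalysed reduction of the bromine trans to the aryl group (Bu3SnH 1.05 equiv, Pd(PPh3)4 cat., toluene, rt) should give 3-[(Z)-2-bromovinyl]-4-{[3-(trimethylsilyl)prop-2-yn-1-yl]oxy}benzyl stearate F6. Silver-catalysed C-desilylation (AgNO3 cat., acetone–water, rt) then returns to the route at 9.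

Step 2. The phenoxide of 4 may expel stearate by 1,6-elimination (quinone-methide formation), leading to benzylic scrambling and oligomers before O-alkylation is complete. The fallback introduces the ester only after the phenol is capped. It sets out from 1: hydrolysis of the benzylic chloride (water–acetone, NaHCO3, 50 °C) should give 2-hydroxy-5-(hydroxymethyl)benzaldehyde F7. Selective phenol alkylation with 5 (K2CO3, acetone, rt) should give 5-(hydroxymethyl)-2-(prop-2-yn-1-yloxy)benzaldehyde F8. Acylation with stearoyl chloride (pyridine, DMAP cat., CH2Cl2, 0 °C) comes back to the route at 6.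

**Further compounds**
F1 | step 4 | 4-{[2-(chloromethyl)prop-2-en-1-yl]oxy}-3-formylbenzyl stearate | O=Cc1cc(COC(=O)CCCCCCCCCCCCCCCCC)ccc1OCC(=C)CCl
F2 | step 4 | {2-[(2-formyl-4-{[(octadecanoyl)oxy]methyl}phenoxy)methyl]prop-2-en-1-yl}triphenylphosphonium chloride | O=Cc1cc(COC(=O)CCCCCCCCCCCCCCCCC)ccc1OCC(=C)C[P+](c1ccccc1)(c1ccccc1)c1ccccc1.[Cl-]
F3 | step 4 | allylic ylide derived from F2 | O=Cc1cc(COC(=O)CCCCCCCCCCCCCCCCC)ccc1OCC(=C)C=P(c1ccccc1)(c1ccccc1)c1ccccc1
F4 | step 3 | 3-formyl-4-{[3-(trimethylsilyl)prop-2-yn-1-yl]oxy}benzyl stearate | O=Cc1cc(COC(=O)CCCCCCCCCCCCCCCCC)ccc1OCC#C[Si](C)(C)C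
F5 | step 3 | 3-(2,2-dibromovinyl)-4-{[3-(trimethylsilyl)prop-2-yn-1-yl]oxy}benzyl stearate | BrC(Br)=Cc1cc(COC(=O)CCCCCCCCCCCCCCCCC)ccc1OCC#C[Si](C)(C)C
F6 | step 3 | 3-[(Z)-2-bromovinyl]-4-{[3-(trimethylsilyl)prop-2-yn-1-yl]oxy}benzyl stearate | Br/C=C\c1cc(COC(=O)CCCCCCCCCCCCCCCCC)ccc1OCC#C[Si](C)(C)C
F7 | step 2 | 2-hydroxy-5-(hydroxymethyl)benzaldehyde | O=Cc1cc(CO)ccc1O
F8 | step 2 | 5-(hydroxymethyl)-2-(prop-2-yn-1-yloxy)benzaldehyde | O=Cc1cc(CO)ccc1OCC#C
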